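**Retrosynthetic overview** (germacrane numbering: C1 ketone, C2/C3 CH2CH2, C4/C5 epoxide, C6 lactone carbinol, C7/C11 butenolide β/α carbons, C12 lactone C=O, C13 CH2OAc, C8 ester carbinol, C9 free carbinol, C10 CHCH3)
1. Target ⇒ isoxazoline-bridged butenolide. The β-hydroxy ketone C1(=O)–C10–C9(OH) is carried as a 4,5-dihydroisoxazole, a temporary ring opened last by N–O cleavage. The C8 methacrylate goes on just before.
2. Key disconnection: the Cα–C(=O) bond C11–C12 of the butenolide is cut together with O6–C12 and C13–OAc. This leaves a ten-membered 2,3-allenol plus CO plus AcOH.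
3. Enabling feature: in the five-membered lactone ring, C11 carries both the carbonyl C12 and the acetoxymethyl carbon C13, and its double bond to C7 is exocyclic to the ten-membered ring. C7=C11–C13–O is therefore a masked vinylidene C7=C11=C13H2 whose central carbon lies 1,4 to O6.
4. Ten-membered ring ⇒ C6–C7 bond by Cr(II) closure of a propargylic chloride onto an α,β-epoxy aldehyde (SE2'). Open chain ⇒ directed nitrile oxide cycloaddition (C1–C10 and O–C9) of a geraniol-derived epoxy oxime with an (S)-enynol made from crotonaldehyde and propargyl chloride.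
5. Order of ring formation: epoxide, dihydroisoxazole, ten-membered carbocycle, butenolide.

Key step: step 12

Remark: the oxime 6 is drawn as its E isomer. Both isomers give the same nitrile oxide, so this geometry has no consequence.

Step 1
Reactants: 1 geraniol
Product: 2 (2R,3R)-2,3-epoxygeraniol
Conditions: Ti(Oi-Pr)4 (cat.), D-(−)-diisopropyl tartrate (cat.), t-BuOOH, 4 Å MS, CH2Cl2, −20 °C
Reagents that add atoms: tert-butyl hydroperoxide, CC(C)(C)OO
Why: Sharpless asymmetric epoxidation touches only the allylic 2,3-alkene and the D-(−)-tartrate catalyst delivers oxygen to the face that gives the (2R,3R)-epoxide, which sets C4 and C5 of the target and keeps the E-derived trans relation of C3 and C6 on the oxirane.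

Step 2
Reactants: 2 (2R,3R)-2,3-epoxygeraniol
Product: 3 (2R,3R)-2,3-epoxygeranyl tert-butyldimethylsilyl ether
Conditions: TBSCl, imidazole, CH2Cl2, 0 °C → rt
Reagents that add atoms: tert-butyldimethylsilyl chloride, CC(C)(C)[Si](C)(C)Cl
Why: Imidazole-promoted silylation of the primary alcohol is a standard protection that runs without alkoxide formation, so no Payne rearrangement is expected and no stereocentre is touched.

Step 3
Reactants: 3 (2R,3R)-2,3-epoxygeranyl tert-butyldimethylsilyl ether
Product: 5 3-[(2R,3R)-3-(tert-butyldimethylsilyloxymethyl)-2-methyloxiran-2-yl]propanal, via secondary ozonide 4 (not isolated)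
Conditions: O3, CH2Cl2, −78 °C; then Me2S, −78 °C → rt
Reagents that add atoms: ozone, [O-][O+]=O
Why: Ozonolysis with reductive work-up cleaves the only C=C bond left, turns the former C6 of geraniol into the aldehyde carbon C1 and leaves epoxide and silyl ether untouched.

Step 4
Reactants: 5 3-[(2R,3R)-3-(tert-butyldimethylsilyloxymethyl)-2-methyloxiran-2-yl]propanal
Product: 6 oxime of 5
Conditions: NH2OH·HCl, pyridine, EtOH, rt
Reagents that add atoms: hydroxylamine hydrochloride, Cl.NO
Why: Oxime condensation of an unhindered aldehyde is fast at room temperature under pyridine buffering, where the distal trisubstituted epoxide is not attacked.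

Step 5
Reactants: 7 propargyl chloride; 8 (E)-crotonaldehyde
Product: 10 rac-(E)-7-chlorohept-2-en-5-yn-4-ol, via lithium acetylide 9 (not isolated)
Conditions: 7, n-BuLi, THF, −78 °C; then 8, −78 °C; H2O quench
Reagents that add atoms: none
Why: 1,2-Addition of a lithium acetylide to an enal is reliable at −78 °C, where lithiated propargyl chloride does not decompose, and it gives the C8 carbinol as a racemate with the E-alkene intact.

Step 6
Reactants: 10 rac-(E)-7-chlorohept-2-en-5-yn-4-ol
Product: 11 (S,E)-7-chlorohept-2-en-5-yn-4-ol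
Conditions: Ti(Oi-Pr)4 (cat.), L-(+)-diisopropyl tartrate (cat.), t-BuOOH (0.6 equiv), 4 Å MS, CH2Cl2, −20 °C
Reagents that add atoms: none
Why: Sharpless kinetic resolution of a secondary E-allylic alcohol: with L-(+)-tartrate the (R)-enantiomer, which turns its alkynyl group away from the delivered oxygen, is epoxidised much faster, so the (S)-alcohol that carries the C8 configuration of the target is recovered just past half conversion.

Step 7
Reactants: 6 oxime of 5; 11 (S,E)-7-chlorohept-2-en-5-yn-4-ol
Product: 15 (1R)-4-chloro-1-[(4R,5R)-4-methyl-3-{2-[(2R,3R)-2-methyl-3-(tert-butyldimethylsilyloxymethyl)oxiran-2-yl]ethyl}-4,5-dihydroisoxazol-5-yl]but-2-yn-1-ol, via hydroximoyl chloride 12 (not isolated), via nitrile oxide 13 (not isolated), via magnesium alkoxide 14 (not isolated)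
Conditions: 6, t-BuOCl, CH2Cl2, −78 °C; transfer into 11, i-PrOH, EtMgBr, CH2Cl2, 0 °C → rt; aqueous work-up
Reagents that add atoms: none
Why: Magnesium-alkoxide-directed nitrile oxide cycloaddition (Huisgen 1,3-dipolar cycloaddition): chelation of the dipole oxygen to the C8 magnesium alkoxide places O on C9 and C1 on C10, brings the dipole to the alkene face syn to the C8–O bond (sets C9), carries the E-geometry into the trans C9/C10 relation (sets C10) and speeds up the alkene over the internal alkyne, while the epoxide stands in for the 4,5-alkene that would otherwise trap the nitrile oxide intramolecularly.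

Step 8
Reactants: 15 isoxazoline carbinol
Product: 16 C8 O-TBS ether of 15 (bis-silyl ether)
Conditions: TBSOTf, 2,6-lutidine, CH2Cl2, −78 °C
Reagents that add atoms: tert-butyldimethylsilyl triflate, CC(C)(C)[Si](C)(C)OS(=O)(=O)C(F)(F)F
Why: Silyl triflate with a non-nucleophilic pyridine base silylates the secondary propargylic alcohol at low temperature without displacing the propargylic chloride, and the siloxy group is chosen because it is a poor leaving group in steps 11 and 12.

Step 9
Reactants: 16 bis-silyl ether
Product: 17 primary epoxy alcohol (C6-OH free, C8-OTBS kept)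
Conditions: HF·pyridine, pyridine, THF, 0 °C
Reagents that add atoms: none
Why: Buffered hydrogen fluoride cleaves the unhindered primary silyl ether much faster than the secondary one, is not basic enough for Payne rearrangement or chloride displacement and is a standard reagent in the presence of trisubstituted epoxides.

Step 10
Reactants: 17 primary epoxy alcohol
Product: 18 α,β-epoxy aldehyde (C6 = CHO; 4R,5S by CIP, same geometry as before)
Conditions: Dess–Martin periodinane, CH2Cl2, 0 °C → rt
Reagents that add atoms: none
Why: Dess–Martin oxidation converts 2,3-epoxy alcohols into α,β-epoxy aldehydes under near-neutral conditions without epimerisation at C5.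

Step 11
Reactants: 18 α,β-epoxy aldehyde
Product: 20 isoxazoline-bridged ten-membered allenol (4R,5R,6S,8R,9R,10R; 7-vinylidene, 6-OH, 8-OTBS, 4,5-epoxide), via propargylchromium species 19 (not isolated)
Conditions: CrCl2 (excess), THF–DMF, rt, slow addition of 18 (high dilution); H2O work-up
Reagents that add atoms: none
Why: Nozaki–Hiyama-type chromium(II) Barbier closure: chromium sits on the primary carbon C13 of 19 and the aldehyde is attacked through the γ-carbon C7 (SE2'), which is the known route from 2-alkynyl halides to α-allenols and mirrors the known allyl-halide closure of the C6–C7 bond of 4,5-epoxygermacranes, the isoxazoline hides the C1 ketone that would otherwise be attacked in a five-membered mode, the C8 siloxy group resists 1,4-elimination, and C6 is set as 6S by macrocyclic control because the folded chain presents the aldehyde with its chromium-bound oxygen turned outward and H5 anti to H6.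

Step 12
Reactants: 20 isoxazoline-bridged ten-membered allenol
Product: 23 isoxazoline-bridged 13-acetoxy-7(11)-en-12,6-olide with 8-OTBS (4R,5R,6S,8R,9R,10R), via alkoxycarbonylpalladium acetate 21 (not isolated), via allylpalladium acetate 22 (not isolated)
Conditions: Pd(OAc)2 (10 mol %), 1,4-benzoquinone, LiOAc, AcOH (few equiv), CO (1 atm), THF, 30 °C
Reagents that add atoms: carbon monoxide, [C-]#[O+]; acetic acid, CC(=O)O
Why: Proposed new method: Pd(OAc)2 under CO turns the only free hydroxyl (O6) into the alkoxycarbonylpalladium 21, whose acyl carbon migrates to the central allene carbon C11 (the C11=C13 π bond lies in the C6–C7–C8 plane and points at the tethered Pd–C bond), so that the C11–C12 bond closes the lactone and leaves allylpalladium 22, which quinone-activated acetate attack at the unhindered CH2 terminus C13 converts into 23 and Pd(0) that the quinone reoxidises. The closest known reaction type is the PdCl2/CuCl2 chlorocyclocarbonylation of 2,3-allenols to 3-chloromethyl-2(5H)-furanones, joined to the acetate/quinone capture of π-allylpalladium known from the 1,4-diacetoxylation of dienes, so only the acetate termination of the allenol carbonylation is new. The one ring closed is the five-membered butenolide, by 5-exo-trig migratory insertion with respect to C11=C13. No stereocentre is created: C6 keeps its configuration because the C6–O bond is never broken, and the tetrasubstituted C7=C11 alkene is the untouched orthogonal π bond of the allene with its geometry fixed by the ring. The step needs hydroxyl, pathway and terminus selectivity: O8 is silylated and O9 is locked in the isoxazoline so that neither an 8,12-olide nor a six-membered lactone can form, CO saturation favours alkoxycarbonylation over 5-endo oxypalladation, the fully substituted C7 sends acetate to C13, and the C8 siloxy group is too poor a leaving group for β-elimination from 22.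

Step 13
Reactants: 23 silylated butenolide
Product: 24 C8 alcohol (8-OH, isoxazoline intact)
Conditions: HF·pyridine, THF, 0 °C → rt
Reagents that add atoms: none
Why: Acidic fluoride removes the remaining secondary silyl ether as in late-stage deprotection of epoxide-bearing macrocycles, and the absence of base prevents translactonisation of the freed O8 onto C12 and loss of the allylic acetate.

Step 14
Reactants: 24 C8 alcohol
Product: 25 C8 methacrylate (isoxazoline intact)
Conditions: methacrylic anhydride, Et3N, DMAP (cat.), CH2Cl2, 0 °C → rt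
Reagents that add atoms: methacrylic anhydride, C=C(C)C(=O)OC(=O)C(C)=C
Why: DMAP-catalysed acylation (Steglich-type) esterifies the only free hydroxyl, O9 being still locked in the isoxazoline, so the 8-O-acyl/9-OH pattern of the target is obtained without any diol differentiation.

Step 15
Reactants: 25 C8 methacrylate
Product: 27 target CNP0185951.1 (4R,5R,6S,8R,9R,10S), via hydroxy imine 26 (not isolated)
Conditions: Mo(CO)6, MeCN–H2O (10:1), 75 °C
Reagents that add atoms: water, O
Why: Molybdenum(0) inserts into the weak N–O bond (reductive isoxazoline cleavage) and water hydrolyses the resulting β-hydroxy imine, which unveils the C1 ketone and the C9 hydroxyl together under neutral conditions that should not epimerise C10, do not reduce electron-poor alkenes and leave the esters and the epoxide alone.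

**Compound list**
1 | geraniol | CC(C)=CCC/C(C)=C/CO | starting material
2 | (2R,3R)-2,3-epoxygeraniol | OC[C@H]1O[C@]1(C)CCC=C(C)C | intermediate
3 | (2R,3R)-2,3-epoxygeranyl TBS ether | CC(C)(C)[Si](C)(C)OC[C@H]1O[C@]1(C)CCC=C(C)C | intermediate
4 | secondary ozonide of 3 (1,2,4-trioxolane, acetal carbon unassigned) | CC(C)(C)[Si](C)(C)OC[C@H]1O[C@]1(C)CCC1OOC(C)(C)O1 | intermediate
5 | 3-[(2R,3R)-3-(TBSO-methyl)-2-methyloxiran-2-yl]propanal | CC(C)(C)[Si](C)(C)OC[C@H]1O[C@]1(C)CCC=O | intermediate
6 | oxime of 5 (E drawn) | CC(C)(C)[Si](C)(C)OC[C@H]1O[C@]1(C)CC/C=N/O | intermediate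
7 | propargyl chloride (3-chloroprop-1-yne) | C#CCCl | starting material
8 | (E)-crotonaldehyde | C/C=C/C=O | starting material
9 | lithium 3-chloroprop-1-ynide | [Li]C#CCCl | intermediate
10 | rac-(E)-7-chlorohept-2-en-5-yn-4-ol | C/C=C/C(O)C#CCCl | intermediate
11 | (S,E)-7-chlorohept-2-en-5-yn-4-ol | C/C=C/[C@H](O)C#CCCl | intermediate
12 | hydroximoyl chloride from 6 | CC(C)(C)[Si](C)(C)OC[C@H]1O[C@]1(C)CCC(Cl)=NO | intermediate
13 | nitrile oxide from 12 | CC(C)(C)[Si](C)(C)OC[C@H]1O[C@]1(C)CCC#[N+][O-] | intermediate
14 | bromomagnesium alkoxide of 11 | C/C=C/[C@H](O[Mg]Br)C#CCCl | intermediate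
15 | isoxazoline carbinol (4R,5R,8R,9R,10R; 8-OH, 6-OTBS, 13-Cl) | CC(C)(C)[Si](C)(C)OC[C@H]1O[C@]1(C)CCC1=NO[C@@H]([C@H](O)C#CCCl)[C@@H]1C | intermediate
16 | bis-silyl ether (8-OTBS, 6-OTBS) | CC(C)(C)[Si](C)(C)OC[C@H]1O[C@]1(C)CCC1=NO[C@@H]([C@H](O[Si](C)(C)C(C)(C)C)C#CCCl)[C@@H]1C | intermediate
17 | primary epoxy alcohol (6-OH, 8-OTBS) | OC[C@H]1O[C@]1(C)CCC1=NO[C@@H]([C@H](O[Si](C)(C)C(C)(C)C)C#CCCl)[C@@H]1C | intermediate
18 | α,β-epoxy aldehyde (C6 = CHO) | O=C[C@H]1O[C@]1(C)CCC1=NO[C@@H]([C@H](O[Si](C)(C)C(C)(C)C)C#CCCl)[C@@H]1C | intermediate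
19 | propargylchromium(III) dichloride from 18 | O=C[C@H]1O[C@]1(C)CCC1=NO[C@@H]([C@H](O[Si](C)(C)C(C)(C)C)C#CC[Cr](Cl)Cl)[C@@H]1C | intermediate
20 | isoxazoline-bridged ten-membered allenol (4R,5R,6S,8R,9R,10R) | CC(C)(C)[Si](C)(C)O[C@@H]1C(=C=C)[C@H](O)[C@H]2O[C@]2(C)CCC2=NO[C@@H]1[C@@H]2C | intermediate
21 | O6-alkoxycarbonylpalladium(II) acetate | CC(C)(C)[Si](C)(C)O[C@@H]1C(=C=C)[C@H](OC(=O)[Pd]OC(C)=O)[C@H]2O[C@]2(C)CCC2=NO[C@@H]1[C@@H]2C | intermediate
22 | allylpalladium(II) acetate (σ form at C13 drawn) | CC(C)(C)[Si](C)(C)O[C@@H]1C2=C(C[Pd]OC(C)=O)C(=O)O[C@@H]2[C@H]2O[C@]2(C)CCC2=NO[C@@H]1[C@@H]2C | intermediate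
23 | 13-acetoxy butenolide, 8-OTBS, isoxazoline | CC(C)(C)[Si](C)(C)O[C@@H]1C2=C(COC(C)=O)C(=O)O[C@@H]2[C@H]2O[C@]2(C)CCC2=NO[C@@H]1[C@@H]2C | intermediate
24 | 13-acetoxy butenolide, 8-OH, isoxazoline | O[C@@H]1C2=C(COC(C)=O)C(=O)O[C@@H]2[C@H]2O[C@]2(C)CCC2=NO[C@@H]1[C@@H]2C | intermediate
25 | 13-acetoxy butenolide, 8-O-methacrylate, isoxazoline | C=C(C)C(=O)O[C@@H]1C2=C(COC(C)=O)C(=O)O[C@@H]2[C@H]2O[C@]2(C)CCC2=NO[C@@H]1[C@@H]2C | intermediate
26 | β-hydroxy imine (C1=NH, 9-OH) | C=C(C)C(=O)O[C@@H]1C2=C(COC(C)=O)C(=O)O[C@@H]2[C@H]2O[C@]2(C)CCC(=N)[C@@H](C)[C@H]1O | intermediate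
27 | CNP0185951.1 (4R,5R,6S,8R,9R,10S) | C=C(C)C(=O)O[C@@H]1C2=C(COC(C)=O)C(=O)O[C@@H]2[C@H]2O[C@]2(C)CCC(=O)[C@@H](C)[C@H]1O | target

**Step count**
- Total step count: 15.
- Longest linear sequence: 13 (steps 1–4 and 7–15).

**Steps most likely to fail**

1. Step 12 (Proposed new method).
   - Acetate capture of the allylpalladium may be slower than β-hydride loss.
   - 5-Endo oxypalladation of the allenol may compete with alkoxycarbonylation.
   - Acetic acid may slowly open the epoxide.
   - Fallback, known chemistry only, sets out from 20. PdCl2 (cat.), CuCl2, CO (1 atm) in THF at rt, the established chlorocyclocarbonylation of 2,3-allenols, should give the 13-chloro butenolide F1. Displacement of its primary allylic chloride with CsOAc in DMF at rt then brings the acetate in as a separate SN2 event and rejoins the route at 23.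

2. Step 11.
   - Ring closure may be slow enough for protonation of the organochromium species.
   - The intrinsic Felkin–Anh bias of the epoxy aldehyde may override macrocyclic control, which means poor or wrong facial selectivity at C6.
   - Fallback sets out from 18. The closure is run as in step 11 and the 6-epi allenol F2, alone or mixed with 20, is oxidised with Dess–Martin periodinane to the macrocyclic allenyl epoxy ketone F3.
   - C6 is then set by C–H instead of C–C bond formation through 1,2-reduction with DIBAL-H in toluene at −78 °C. Hydride addition to the ketone has the opposite Felkin–Anh sense to carbon addition to the aldehyde and should therefore favour the 5,6-syn alcohol. The route is rejoined at 20.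

3. Step 15.
   - The low-valent metal may complex or reduce the methacrylate C=C bond or ionise the allylic acetate.
   - The liberated ammonia may add to the methacrylate.
   - Fallback sets out from 23 and moves the N–O cleavage ahead of the methacrylate. Raney nickel, H2 and B(OH)3 in MeOH–H2O should give, through the silylated hydroxy imine F4, the silylated β-hydroxy ketone F5.
   - Chloroacetic anhydride and pyridine mask O9 as the 9-O-chloroacetate F6. HF·pyridine frees O8 to give the 8-alcohol F7. Methacrylic anhydride with DMAP gives the mixed diester F8.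
   - Thiourea in EtOH at 40 °C removes only the chloroacetate, and the route is rejoined at 27.

**Further compounds**
F1 | step 12 | 13-chloro butenolide, 8-OTBS, isoxazoline | CC(C)(C)[Si](C)(C)O[C@@H]1C2=C(CCl)C(=O)O[C@@H]2[C@H]2O[C@]2(C)CCC2=NO[C@@H]1[C@@H]2C
F2 | step 11 | 6-epi allenol (6R epimer of 20) | CC(C)(C)[Si](C)(C)O[C@@H]1C(=C=C)[C@@H](O)[C@H]2O[C@]2(C)CCC2=NO[C@@H]1[C@@H]2C
F3 | step 11 | macrocyclic allenyl epoxy ketone (C6 = C=O) | CC(C)(C)[Si](C)(C)O[C@@H]1C(=C=C)C(=O)[C@H]2O[C@]2(C)CCC2=NO[C@@H]1[C@@H]2C
F4 | step 15 | silylated hydroxy imine (8-OTBS, C1=NH, 9-OH) | CC(C)(C)[Si](C)(C)O[C@@H]1C2=C(COC(C)=O)C(=O)O[C@@H]2[C@H]2O[C@]2(C)CCC(=N)[C@@H](C)[C@H]1O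
F5 | step 15 | silylated β-hydroxy ketone (8-OTBS, 9-OH) | CC(C)(C)[Si](C)(C)O[C@@H]1C2=C(COC(C)=O)C(=O)O[C@@H]2[C@H]2O[C@]2(C)CCC(=O)[C@@H](C)[C@H]1O
F6 | step 15 | 9-O-chloroacetate, 8-OTBS | CC(C)(C)[Si](C)(C)O[C@@H]1C2=C(COC(C)=O)C(=O)O[C@@H]2[C@H]2O[C@]2(C)CCC(=O)[C@@H](C)[C@H]1OC(=O)CCl
F7 | step 15 | 8-alcohol, 9-O-chloroacetate | O[C@@H]1C2=C(COC(C)=O)C(=O)O[C@@H]2[C@H]2O[C@]2(C)CCC(=O)[C@@H](C)[C@H]1OC(=O)CCl
F8 | step 15 | 8-O-methacrylate, 9-O-chloroacetate | C=C(C)C(=O)O[C@@H]1C2=C(COC(C)=O)C(=O)O[C@@H]2[C@H]2O[C@]2(C)CCC(=O)[C@@H](C)[C@H]1OC(=O)CCl
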